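The data were computed from invented constants, and the scatter is random.

Two questions stand here, the ratio of side product to target early and late in the flask, and I want one number to answer both.

| flask | substrate | partner | free catalyst | remark | time |
|---|---|---|---|---|---|
| summer | 72 mM | 1 equiv | 1.1 mol% | run made earlier |  |
| flask | 36 mM | 1.00 equiv | 1.1 mol% |  | 3.0 d |

summer run (percent of the substrate charged)

| time / h | side product / % | target / % |
|---|---|---|
| 0.667 | 19.2 | 40.9 |
| 2.00 | 30.9 | 66.3 |
| 3.00 | 31.7 | 68.3 |
| 5.00 | 31.8 | 67.9 |
| 8.00 | 31.1 | 69.5 |

(readings scatter by 0.5 percentage points)

1. ratio of side product to target at 4.0 min
2. ratio of side product to target at 3.0 d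

- the analysis behind the earlier runs scatters by 0.5 percentage points, standard deviation
- steps under discussion: substrate + free catalyst <-> free catalyst + open intermediate; free catalyst + open intermediate <-> catalyst intermediate; partner + catalyst intermediate -> free catalyst + target; open intermediate -> side product
- no earlier run changes the charge of free catalyst; that part of a forecast is a guess

Side product and target both leave from the open intermediate, the first by first-order loss, the second after capture by free catalyst. I take the ratio of the two rates as fixed, which is my assumption and does not follow from free catalyst staying near its charge; if it holds, integrating them gives that same ratio for the amounts at any time. The last readings of the summer run give 0.460, and the first gives 0.469, both with their scatter. Multiplied by the summer catalyst concentration, this gives 0.364 mM, the break-even catalyst concentration, where on that assumption the ratio reads one; it is a selectivity factor in concentration units.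

Divided by the 0.396 mM of catalyst in the flask, it gives my dimensionless number, 0.920, for both times. One number may not be enough: I expect partner in the flask to end near 17.2 mM, lower than the 22.0 mM reached in the summer run.

The forecast gives 1 (0.85 to 1.6) early and 0.92 (0.8 to 1.05) late, saying “the ratio should roughly double”.

The flask gives 0.937 at 4.0 min and 0.962 at 3.0 d.

    substrate + free catalyst ⇌ free catalyst + open intermediate (K = 2.00, k = 0.760 /M/s)
    free catalyst + open intermediate ⇌ catalyst intermediate (K = 250 /M, k = 3.30 /M/s)
    partner + catalyst intermediate → free catalyst + target (k = 1.50 /M/s)
    open intermediate → side product (k = 8.30 × 10⁻⁴ /s)

Against my 0.920, the flask ends 0.0420 higher, with target at 51.0% and side product at 49.0% at 3.00 d. A second flask, equal but for 0.28 mol% of free catalyst, gets 3.61 from the same break-even concentration, and it stands at 3.37 with target at 22.9%.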